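(The data were generated by integration for substances that don't exist, and the scatter is random.)

The vessel is closed, stirred and held at one temperature, the gas phase above it is held, and at the start none of that gas is in solution.

in all of them: gas phase 55 mM (held); free catalyst 0.41 mM

| run | starting material | remark | time |
|---|---|---|---|
| eta | 0.55 M | run made earlier |  |
| zeta | 2.2 M | run made earlier |  |
| north-west | 0.50 M |  | 4.0 h |
| east | 0.80 M |  | 4.0 h |
| west | 1.2 M |  | 4.0 h |
| south | 1.5 M |  | 4.0 h |

| run | time / min | product / % |
|---|---|---|
| eta | 30.0 | 18 |
| eta | 60.0 | 26 |
| eta | 90.0 | 37 |
| eta | 120 | 42 |
| zeta | 10.0 | 3 |
| zeta | 20.0 | 4 |
| zeta | 50.0 | 11 |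
| zeta | 120 | 18 |

(standard deviation of a reading: 2 percentage points)

- at the start none of the gas phase is in solution
- "hardly changes" means that all values lie within two and a half points (for a concentration: within two and a half percent of the largest)

1. amount of product at the end, in percent of the starting material charged for north-west, east, west, south, in this order
2. how the row runs (rises, then falls / rises all the way / hardly changes / falls, then rises / falls all the way)

Read the two runs as a ladder of times, fastest rung first. If each product takes up one gas, a solution at saturation holds 10.0 % of eta's charge, and eta's first reading, 18 % at 30.0 min, is more than that, so in eta gas has to keep crossing, and at that pace a solution-full lasts you 16.7 min. On the next rung, in zeta, the readings put the pace from 50.0 min to 120 min at about half of the pace up to 50.0 min, while they leave 82.0 % of zeta's starting material, so in these readings the pace falls by more than the starting material does. Further up the ladder, eta's first pace would use up its charge in 2.78 h, which is shorter than the 4.0 h asked for.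

So I reckon like this: let the product made by a common time climb with the charge and level off, as in a half-saturation law, which makes the percentage go as one over the sum of the charge and a fixed charge. Eta's 42 % and zeta's 18 % at 120 min then give 0.688 M, the crossing charge, the charge at which this law puts the product made by that time at half its ceiling; it is a reading and carries the scatter of 2 percentage points. My own commitment is a falling row, with south at 0.543 of north-west's percentage at 120 min.

The forecast says 49 %, 41 %, 33 % and 29 %, a row that falls all the way, on the ground that “Absolute product rises, but percent falls throughout.” Its south stands at 0.592 of its north-west at 4.0 h, a later time than the 120 min of my ratio.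

The flasks give 57.7 %, 50.5 %, 43.3 % and 39.1 %, a row that falls all the way.

    gas phase ⇌ dissolved gas, rate k1*(csat - [dissolved gas]) (kL = 0.0880 /min)
    starting material + dissolved gas + free catalyst → free catalyst + product (k = 4000 /M²/min)
    2 free catalyst → spent catalyst (k = 220 /M/min)

Free catalyst stands at 2.26 % of its charge in north-west and at 2.26 % in south at 4.00 h. Use the crossing charge 0.688 M once more, at 2.00 h: it puts west at 0.629 of north-west, and west and north-west stand at 28.9 % and 43.5 % of product, a ratio of 0.664. For south it gives 0.543, and the flask ratio at that time is 0.580. At 4.00 h south stands at 0.678 of north-west.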